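## Analysis of the target

Target 12 is an achiral bibenzyl in which ring B (3-methoxyphenyl) and the hexasubstituted ring A are joined by the two-carbon bridge Ca–Cb, with Ca on C1 of ring A and Cb on ring B; there are no stereocentres and no rings other than the five benzene rings. Ring A carries the bridge at C1, 4-hydroxybenzyl groups at C2, C4 and C6, a free hydroxyl at C3 and a methoxy group at C5, so its two oxygens differ and must be told apart somewhere in the route. The sensitive groups are the four phenols (air oxidation, quinone methide formation from the 4-hydroxybenzyl units) and the diarylmethane bonds to the very electron-rich ring A, which strong acid can cleave by retro-Friedel–Crafts reaction. Late steps should therefore be neutral or basic, with the phenols masked until the end. The hard bond is C1–Ca: C1 lies between the benzyl-bearing carbons C2 and C6 and is meta to both ring oxygens, so electrophilic substitution cannot reach it, whereas C2, C4 and C6 are ortho or para to every oxygen. The strategy rests on two features. The bridge is an unbranched ethylene unit with a different aryl group at each end, so it can come from a vinyl group that is arylated at both carbons in one operation. C1 corresponds to the third oxygen of a phloroglucinol-type precursor, so that oxygen can be turned into a triflate and ring A enters as the electrophile.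

## Retrosynthetic reasoning

**12 from 11.** The four O–benzyl bonds (three on the pendant rings, one on O3 of ring A) are cut last. Masking every phenol as a benzyl ether lets one neutral hydrogenolysis finish the synthesis and keeps acid away from the diarylmethane bonds.

**11 from 10.** The Cb–H bond is traced back to a Cb–B bond. Boronate 10 carries the pinacol boronate on the benzylic carbon next to ring B, and fluoride-promoted protodeboronation removes it. The boron is a traceless handle, present only because the key step needs it.

**10 from 5, 6 and 7.** Two bonds are cut at once: C1–Ca and Cb–ring B. The two bridge carbons come from the vinyl group of 7. Ring B comes from 6 through aryllithium 8, which adds to boron to give ate complex 9. Ring A comes as triflate 5. Cutting here, and not at a benzyl group or inside a ring, leaves the crowded hexasubstituted ring as the electrophile, so it never has to be metalated. The forward reaction must make the aryl group shift from boron to Cb faster than any group transfers directly from boron to palladium.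

**5 from 4.** The O–S bond of the triflate is cut. Phenol 4 has a single free hydroxyl, on the carbon that becomes C1, so triflation needs no selectivity.

**4 from 2 and 3.** The three ring A–CH2 bonds at C2, C4 and C6 are cut together, so one molecule of 2 takes up three molecules of alcohol 3 and releases three molecules of water. Every free ring position of 2 is ortho or para to all three oxygens, so threefold Friedel–Crafts benzylation with the cation from 3 can only give 4. Keeping one phenol free in 2 maintains the nucleophilicity of the ring and leaves exactly the hydroxyl that is triflated next.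

**2 from 1.** One O–benzyl bond is cut. Symmetric resorcinol 1 is mono-benzylated at the outset, so the unavoidable statistical differentiation of O1 and O3 falls on the cheapest material, and O5 already carries its methyl group.

## Alternatives that were turned down

Alternative 1: ring A by cyclotrimerisation of a silicon-tethered triyne.
- Disconnection: ring A is cut into three alkynes, held in one chain by a Si–C and a Si–O tether (triyne A1).
- Forward key step: a [2+2+2] cyclotrimerisation of A1 catalysed by RhCl(PPh3)3 would form C6–C1, C2–C3 and C4–C5 and give tricycle A2, in which ring A is fused to a silaindane and a benzoxasilole ring. Cleavage of the benzylic C–Si bonds and the Si–O bond, then debenzylation, would follow.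
- For it: the positions of all six substituents are fixed by connectivity, no hindered intermolecular coupling is needed, and intramolecular cyclotrimerisation is usually efficient. On regiochemical certainty it is at least as strong as the chosen route.
- Against it: A1 contains a siloxyalkyne and a methoxyalkyne, both hydrolytically fragile, and two silicon-bearing stereocentres that give diastereomer mixtures. Assembling A1 takes many steps. Three silicon bonds must then be cleaved after the key step.
- Comparison: the chosen route reaches an equally unambiguous ring A in three steps by electrophilic substitution, so the longer construction buys nothing here.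

Alternative 2: biomimetic aldol folding of a polyketone.
- Disconnection: the C1–C2 bond of ring A is cut, unfolding it to cinnamoyl triketone A3.
- Forward key step: under base the terminal methylene of A3 would add to the cinnamoyl carbonyl; dehydration and enolisation would give stilbene resorcinol A4. Mono-O-methylation, alkene hydrogenation and debenzylation would follow.
- For it: it mirrors the likely biosynthesis, needs no transition metal for ring construction, and reduces the alkene and removes the benzyl groups in one step.
- Against it: the nucleophile required is the least acidic carbon of A3, since the two doubly activated benzyl-bearing positions deprotonate first. Conjugate addition to the enone and O-cyclisation to pyranones compete. A4 has two equivalent hydroxyls, so the methyl ether must be installed by a late statistical mono-methylation.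
- Comparison: the chosen route puts its one statistical step first, on compound 1, and uses no multiply enolisable intermediate.

Alternative 3: Catellani double ortho-benzylation with Heck termination.
- Disconnection: C2–CH2, C6–CH2 and C1–Ca are cut in one step.
- Forward key step: aryl iodide A5 would be benzylated at both ortho C–H positions by benzyl chloride A6 under palladium catalysis with norbornene A8 as mediator. Ipso Heck coupling with 3-methoxystyrene A7 would then give stilbene A9. One hydrogenation would reduce the alkene and remove the benzyl groups.
- For it: it is the most convergent plan, forming three C–C bonds in one step, and it needs no boron detour. In step economy after the aryl halide it is stronger than the chosen route.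
- Against it: both ortho C–H bonds of A5 lie between the palladium-bearing carbon and an alkoxy group, the substitution pattern in which palladacycle formation is slowest. Benzyl chlorides can add directly to zerovalent palladium instead of reaching the palladacycle to give tetravalent palladium. The iodine of A5 is meta to both oxygens, so A5 itself needs a sterically directed C–H functionalisation to prepare.
- Comparison: the chosen route installs all three benzyl groups by simple electrophilic aromatic substitution, where ring A is most reactive, and leaves a single demanding palladium step.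

Key step: step 4

Assumption: the only stereocentre of the route, the boron-bearing carbon of 10, is removed in step 5; it is left uncontrolled and 10 is drawn without configuration.

## Route

Step 1
Reactants: 1 5-methoxyresorcinol
Product: 2 3-(benzyloxy)-5-methoxyphenol
Conditions: BnBr (0.9 equiv), K2CO3 (1.0 equiv), acetone, reflux
Reagents that add atoms: benzyl bromide, BrCc1ccccc1
Why: Williamson ether synthesis on one of two equivalent phenols; limiting benzyl bromide should favour the mono-ether, and unreacted 1 (more polar, base-soluble) and the neutral bis-ether should be separable and 1 recyclable.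

Step 2
Reactants: 2 3-(benzyloxy)-5-methoxyphenol; 3 4-(benzyloxy)benzyl alcohol (three molecules are incorporated per molecule of 2)
Product: 4 3-(benzyloxy)-2,4,6-tris[4-(benzyloxy)benzyl]-5-methoxyphenol
Conditions: 3 (3.3 equiv in all) added in portions, Sc(OTf)3 (10 mol%), MeNO2, 40 °C
Reagents that add atoms: two further molecules of 4-(benzyloxy)benzyl alcohol 3, OCc1ccc(OCc2ccccc2)cc1.OCc1ccc(OCc2ccccc2)cc1
Why: Threefold Friedel–Crafts benzylation with a benzylic alcohol under Lewis-acid catalysis, releasing three molecules of water; the 4-alkoxybenzyl cation from 3 attacks the three free positions of 2, each ortho or para to all three oxygens, so whatever the order of the three substitutions only one product is possible. O-alkylation of the phenol would give an acid-labile 4-alkoxybenzyl aryl ether that reionises and funnels to C-alkylation, and the pendant rings are far less nucleophilic than ring A, so slow addition of 3 keeps self-condensation of the cation down.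

Step 3
Reactants: 4 3-(benzyloxy)-2,4,6-tris[4-(benzyloxy)benzyl]-5-methoxyphenol
Product: 5 3-(benzyloxy)-2,4,6-tris[4-(benzyloxy)benzyl]-5-methoxyphenyl trifluoromethanesulfonate
Conditions: Tf2O, pyridine, CH2Cl2, 0 °C to rt
Reagents that add atoms: trifluoromethanesulfonic anhydride, O=S(=O)(OS(=O)(=O)C(F)(F)F)C(F)(F)F
Why: O-triflation of the only free phenol; 2,6-disubstituted phenols are triflated routinely because sulfur is attacked by the small oxygen nucleophile, and ring A has no free carbon left for C-sulfonylation.

Step 4
Reactants: 5 3-(benzyloxy)-2,4,6-tris[4-(benzyloxy)benzyl]-5-methoxyphenyl trifluoromethanesulfonate; 6 3-bromoanisole; 7 vinylboronic acid pinacol ester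
Product: 10 2-[2-{3-(benzyloxy)-2,4,6-tris[4-(benzyloxy)benzyl]-5-methoxyphenyl}-1-(3-methoxyphenyl)ethyl]-4,4,5,5-tetramethyl-1,3,2-dioxaborolane (configuration at the boron-bearing carbon not controlled), via 3-methoxyphenyllithium 8 (not isolated), via lithium vinylboronate complex 9 (not isolated)
Conditions: 6, n-BuLi, THF, −78 °C; then 7 (slight excess over 8), −78 °C to rt; volatiles removed, fresh THF; then 5, Pd(OAc)2 (5 mol%), 1,1'-bis[bis(3,5-dimethylphenyl)phosphino]-2,2'-bis[(dimethylamino)(phenyl)methyl]ferrocene (MandyPhos-type ligand, 6 mol%), THF, 60 °C
Reagents that add atoms: none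
Why: Bromine–lithium exchange on 6 gives 8, which adds to boron of 7 to form four-coordinate ate complex 9; removing the volatiles strips 1-bromobutane so no halide source accompanies 9. Zerovalent palladium, formed from Pd(OAc)2 and the bisphosphine, inserts into the C1–O bond of 5, and because triflate does not coordinate, the resulting divalent arylpalladium is cationic and binds the vinyl group of 9. This π-activation triggers a 1,2-shift of the 3-methoxyphenyl group from boron to Cb, anti to palladium, which ends up on Ca; C(sp2)–C(sp3) reductive elimination then forms C1–Ca and regenerates zerovalent palladium. The closest known reaction type is the palladium-catalysed conjunctive cross-coupling of vinylboron ate complexes with aryl triflates, applied here to a di-ortho-substituted triflate. No ring is closed. Cb becomes a stereocentre in the migration step and its configuration would follow the ligand, but it is erased in step 5, so either enantiomer or the racemate of the ligand serves. The selectivity needed is metallate shift over direct transmetalation of aryl or vinyl from boron; the triflate leaving group, the halide-free medium and the wide-bite-angle ligand secure it, and the two flanking benzyl groups hinder a four-centre transmetalation at palladium more than attack on a bound alkene. The same ortho congestion should speed reductive elimination relative to β-hydride elimination.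

Step 5
Reactants: 10 2-[2-{3-(benzyloxy)-2,4,6-tris[4-(benzyloxy)benzyl]-5-methoxyphenyl}-1-(3-methoxyphenyl)ethyl]-4,4,5,5-tetramethyl-1,3,2-dioxaborolane
Product: 11 1-(benzyloxy)-2,4,6-tris[4-(benzyloxy)benzyl]-3-methoxy-5-[2-(3-methoxyphenyl)ethyl]benzene
Conditions: TBAF·3H2O (3 equiv), toluene, 60 °C
Reagents that add atoms: none
Why: Fluoride-promoted protodeboronation of a benzylic pinacol boronate; fluoride adds to boron and the tetracoordinate boronate hands the benzylic carbon, whose incipient negative charge is stabilised by ring B, to a proton of water. Benzyl ethers, methyl ethers and the diarylmethane bonds are inert to these conditions.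

Step 6
Reactants: 11 1-(benzyloxy)-2,4,6-tris[4-(benzyloxy)benzyl]-3-methoxy-5-[2-(3-methoxyphenyl)ethyl]benzene
Product: 12 2,4,6-tris(4-hydroxybenzyl)-3-methoxy-5-[2-(3-methoxyphenyl)ethyl]phenol (CNP0285788.0)
Conditions: H2 (1 atm), 10% Pd/C, EtOAc/MeOH, rt
Reagents that add atoms: none
Why: Catalytic hydrogenolysis of four aryl benzyl ethers; the diarylmethane bonds, the bibenzyl bridge and both methyl ethers are stable to these conditions, and the neutral medium avoids acid-induced loss of 4-hydroxybenzyl groups from ring A.

## Compound list

1 | 5-methoxyresorcinol | COc1cc(O)cc(O)c1 | starting material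
2 | 3-(benzyloxy)-5-methoxyphenol | COc1cc(O)cc(OCc2ccccc2)c1 | intermediate
3 | 4-(benzyloxy)benzyl alcohol | OCc1ccc(OCc2ccccc2)cc1 | starting material
4 | 3-(benzyloxy)-2,4,6-tris[4-(benzyloxy)benzyl]-5-methoxyphenol | COc1c(Cc2ccc(OCc3ccccc3)cc2)c(OCc2ccccc2)c(Cc2ccc(OCc3ccccc3)cc2)c(O)c1Cc1ccc(OCc2ccccc2)cc1 | intermediate
5 | 3-(benzyloxy)-2,4,6-tris[4-(benzyloxy)benzyl]-5-methoxyphenyl trifluoromethanesulfonate | COc1c(Cc2ccc(OCc3ccccc3)cc2)c(OCc2ccccc2)c(Cc2ccc(OCc3ccccc3)cc2)c(OS(=O)(=O)C(F)(F)F)c1Cc1ccc(OCc2ccccc2)cc1 | intermediate
6 | 3-bromoanisole | COc1cccc(Br)c1 | starting material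
7 | vinylboronic acid pinacol ester | C=CB1OC(C)(C)C(C)(C)O1 | starting material
8 | 3-methoxyphenyllithium | [Li]c1cccc(OC)c1 | intermediate
9 | lithium (3-methoxyphenyl)(vinyl)(pinacolato)borate | [Li+].C=C[B-]1(c2cccc(OC)c2)OC(C)(C)C(C)(C)O1 | intermediate
10 | 2-[2-{3-(benzyloxy)-2,4,6-tris[4-(benzyloxy)benzyl]-5-methoxyphenyl}-1-(3-methoxyphenyl)ethyl]-4,4,5,5-tetramethyl-1,3,2-dioxaborolane (configuration at the boron-bearing carbon not controlled) | COc1cccc(C(Cc2c(Cc3ccc(OCc4ccccc4)cc3)c(OCc3ccccc3)c(Cc3ccc(OCc4ccccc4)cc3)c(OC)c2Cc2ccc(OCc3ccccc3)cc2)B2OC(C)(C)C(C)(C)O2)c1 | intermediate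
11 | 1-(benzyloxy)-2,4,6-tris[4-(benzyloxy)benzyl]-3-methoxy-5-[2-(3-methoxyphenyl)ethyl]benzene | COc1cccc(CCc2c(Cc3ccc(OCc4ccccc4)cc3)c(OCc3ccccc3)c(Cc3ccc(OCc4ccccc4)cc3)c(OC)c2Cc2ccc(OCc3ccccc3)cc2)c1 | intermediate
12 | 2,4,6-tris(4-hydroxybenzyl)-3-methoxy-5-[2-(3-methoxyphenyl)ethyl]phenol | COc1cccc(CCc2c(Cc3ccc(O)cc3)c(O)c(Cc3ccc(O)cc3)c(OC)c2Cc2ccc(O)cc2)c1 | target

## Step count and least certain steps

Total step count: 6. Longest linear sequence: 6 steps (1 → 2 → 4 → 5 → 10 → 11 → 12).

**Step 4 (key step).**
- What may go wrong: oxidative addition into the C1–O bond, flanked by two benzyl groups on an electron-rich ring, may be slow. Cleavage of the triflate at sulfur would then return phenol 4. Direct transfer of the aryl or vinyl group from boron to palladium could outrun the metallate shift.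
- Fallback: from 5, Sonogashira coupling with commercial 1-ethynyl-3-methoxybenzene F1 (PdCl2(PPh3)2, CuI, Et3N, DMF, 80 °C) should give 1-(benzyloxy)-2,4,6-tris[4-(benzyloxy)benzyl]-3-methoxy-5-[(3-methoxyphenyl)ethynyl]benzene F2. The linear alkyne is the least sterically demanding carbon partner for the crowded C1. Hydrogenation of F2 over Pd/C would saturate the alkyne and cleave the four benzyl ethers in one operation, returning to the route at 12 and bypassing 10 and 11.

**Step 2.**
- What may go wrong: the third benzylation may stall as ring A fills and its flanked alkoxy groups twist out of conjugation. Excess cation may then alkylate the pendant 4-benzyloxyphenyl rings, or the Lewis acid may loosen the O-benzyl group.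
- Fallback: carry out the threefold benzylation on the more nucleophilic resorcinol 1 with three molecules of 3 under the same type of catalysis to give 2,4,6-tris[4-(benzyloxy)benzyl]-5-methoxybenzene-1,3-diol F3. Then mono-O-benzylate one of its two equivalent hydroxyls (BnBr, K2CO3, acetone), accepting a later statistical step, and return to the route at 4.

**Step 5.**
- What may go wrong: protonolysis of the C–B bond at a hindered secondary centre may be slow, allowing adventitious oxidation of the boronate.
- Fallback: from 10, oxidise the C–B bond with NaOH/H2O2 to 2-{3-(benzyloxy)-2,4,6-tris[4-(benzyloxy)benzyl]-5-methoxyphenyl}-1-(3-methoxyphenyl)ethanol F4. Acetylate (Ac2O, pyridine) to 2-{3-(benzyloxy)-2,4,6-tris[4-(benzyloxy)benzyl]-5-methoxyphenyl}-1-(3-methoxyphenyl)ethyl acetate F5. Hydrogenolysis over Pd/C should then remove the benzylic acetate together with the four benzyl ethers, returning to the route at 12.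

## Further compounds

F1 | step 4 | 1-ethynyl-3-methoxybenzene | COc1cccc(C#C)c1
F2 | step 4 | 1-(benzyloxy)-2,4,6-tris[4-(benzyloxy)benzyl]-3-methoxy-5-[(3-methoxyphenyl)ethynyl]benzene | COc1cccc(C#Cc2c(Cc3ccc(OCc4ccccc4)cc3)c(OCc3ccccc3)c(Cc3ccc(OCc4ccccc4)cc3)c(OC)c2Cc2ccc(OCc3ccccc3)cc2)c1
F3 | step 2 | 2,4,6-tris[4-(benzyloxy)benzyl]-5-methoxybenzene-1,3-diol | COc1c(Cc2ccc(OCc3ccccc3)cc2)c(O)c(Cc2ccc(OCc3ccccc3)cc2)c(O)c1Cc1ccc(OCc2ccccc2)cc1
F4 | step 5 | 2-{3-(benzyloxy)-2,4,6-tris[4-(benzyloxy)benzyl]-5-methoxyphenyl}-1-(3-methoxyphenyl)ethanol (racemic) | COc1cccc(C(O)Cc2c(Cc3ccc(OCc4ccccc4)cc3)c(OCc3ccccc3)c(Cc3ccc(OCc4ccccc4)cc3)c(OC)c2Cc2ccc(OCc3ccccc3)cc2)c1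
F5 | step 5 | 2-{3-(benzyloxy)-2,4,6-tris[4-(benzyloxy)benzyl]-5-methoxyphenyl}-1-(3-methoxyphenyl)ethyl acetate (racemic) | COc1cccc(C(OC(C)=O)Cc2c(Cc3ccc(OCc4ccccc4)cc3)c(OCc3ccccc3)c(Cc3ccc(OCc4ccccc4)cc3)c(OC)c2Cc2ccc(OCc3ccccc3)cc2)c1
A1 | alternative 1 | silicon-tethered triyne with a methoxyalkyne, an internal alkyne and a siloxyalkyne (mixture of diastereomers) | COC#CC(c1ccc(OCc2ccccc2)cc1)[Si](C)(C)C(Cc1cccc(OC)c1)C#CC(c1ccc(OCc2ccccc2)cc1)[Si](C)(C)OC#CCc1ccc(OCc2ccccc2)cc1
A2 | alternative 1 | ring A fused to a 2-silaindane ring and a benzoxasilole ring (mixture of diastereomers) | COc1c(Cc2ccc(OCc3ccccc3)cc2)c2O[Si](C)(C)C(c3ccc(OCc4ccccc4)cc3)c2c2c1C(c1ccc(OCc3ccccc3)cc1)[Si](C)(C)C2Cc1cccc(OC)c1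
A3 | alternative 2 | (E)-4,6-bis[4-(benzyloxy)benzyl]-9-[4-(benzyloxy)phenyl]-1-(3-methoxyphenyl)non-1-ene-3,5,7-trione | COc1cccc(/C=C/C(=O)C(Cc2ccc(OCc3ccccc3)cc2)C(=O)C(Cc2ccc(OCc3ccccc3)cc2)C(=O)CCc2ccc(OCc3ccccc3)cc2)c1
A4 | alternative 2 | 2,4,6-tris(4-benzyloxybenzyl)-5-[(E)-2-(3-methoxyphenyl)ethenyl]benzene-1,3-diol | COc1cccc(/C=C/c2c(Cc3ccc(OCc4ccccc4)cc3)c(O)c(Cc3ccc(OCc4ccccc4)cc3)c(O)c2Cc2ccc(OCc3ccccc3)cc2)c1
A5 | alternative 3 | 1-(benzyloxy)-2-[4-(benzyloxy)benzyl]-5-iodo-3-methoxybenzene | COc1cc(I)cc(OCc2ccccc2)c1Cc1ccc(OCc2ccccc2)cc1
A6 | alternative 3 | 4-(benzyloxy)benzyl chloride | ClCc1ccc(OCc2ccccc2)cc1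
A7 | alternative 3 | 3-methoxystyrene | COc1cccc(C=C)c1
A8 | alternative 3 | norbornene (bicyclo[2.2.1]hept-2-ene) | C1=CC2CCC1C2
A9 | alternative 3 | 1-(benzyloxy)-2,4,6-tris(4-benzyloxybenzyl)-3-methoxy-5-[(E)-2-(3-methoxyphenyl)ethenyl]benzene | COc1cccc(/C=C/c2c(Cc3ccc(OCc4ccccc4)cc3)c(OCc3ccccc3)c(Cc3ccc(OCc4ccccc4)cc3)c(OC)c2Cc2ccc(OCc3ccccc3)cc2)c1
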